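Remarks that apply throughout:
- Atom labels follow carotenoid numbering: ring C1 (gem-dimethyl carbon) to C6 (chain-bearing carbinol), C5 the methyl carbinol, chain C7–C15 and then C15'–C10' (carboxyl carbon).
- Assumption: the usual face rule of the tartrate-controlled epoxidation (L-(+)-tartrate gives the 2S-type arrangement at the hydroxymethyl-bearing carbon) is taken to hold for 2; if the sense proved opposite, D-(−)-diethyl tartrate would be used with no other change.
- Assumption: 1, 8, 12 and 13 are taken as catalogue compounds (8 is commonly sold as an E/Z mixture, to be enriched in the E isomer or purified after use).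
- Consistency check of the stereochemistry: (1S,6S)-3 with inversion at C5 and retention of the C6–O bond maps exactly onto the (5R,6R) target. The C6 descriptor changes from S to R along the route only because C7 changes CIP rank, not because the centre is touched.
- All polyenes from 9 onward are handled in dim light under argon.

## Structural features

The target is a C27 apocarotenoid acid. A 2,6,6-trimethylcyclohexane ring (C1–C6) is joined through C6 to an all-E heptaenoic acid chain (C7 to C10') with methyl branches at C9, C13 and C13'. The only stereocentres are the two adjacent, fully substituted carbinol carbons C5 (R) and C6 (R), whose hydroxyls are trans on the ring. C6 is neopentyl on both sides, lying between the quaternary C1 and C5. The methyl pattern is head-to-tail from C9 to C13 but reversed across C15=C15', so a single isoprenoid C5 olefination reagent cannot supply the whole chain. The fragile features are the seven conjugated E alkenes (light, oxygen, acid, and E/Z leakage in every olefination) and the C6 hydroxyl, which is tertiary and allylic to the polyene and so ionises readily under acid. The real difficulty is to create the contiguous tertiary trans-diol in one absolute sense on a ring with no other handle (a cis-dihydroxylation would give the wrong relative configuration), and then to attach the chain to the hindered C6. The key step exploits the fact that C5 and C6 are the two carbons of the tetrasubstituted C5=C6 alkene of the achiral β-ring, with C7 as an allylic CH2OH directing group: syn delivery of one oxygen to one alkene face, followed by anti opening at C5, turns a cis-oxirane into the trans-diol.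

## Logic of the disconnections

20 ⇒ 18 (through 19). No skeletal bond is cut; the carboxyl and the two carbinol hydroxyls are traded for an ethyl ester and two silyl ethers. This keeps the acid and the acid-labile tertiary allylic C6 hydroxyl masked during chain assembly. The forward step may use only fluoride and hydroxide, never acid.

18 ⇒ 11 + 17. The C11=C12 double bond is cut. It is a disubstituted E alkene between two methyl-bearing alkenes, well suited to carbonyl olefination. The cut also places the whole region where the methyl pattern reverses inside 17, so the ring-bearing partner needs only one regular C5 extension. The polyene is split into a C15 and a C12 piece of similar size. The forward step must be E-selective, and the extended anion of 17 must react through its phosphorus-bearing carbon.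

17 ⇒ 16 ⇒ 15 ⇒ 14. The C12–P bond and then the C12–Br bond are cut, and C12 is raised to the carbonyl level of 14. The gain is in function only, but it lets the nucleophilic carbon of 17 derive from a formyl carbon. The forward steps need chemoselective reduction of a formyl group beside a conjugated ester, and substitution at an allylic terminus without transposition or loss of E geometry.

14 ⇒ 12 + 13. The C11'=C12' double bond is cut. This reveals the symmetrical 12, which already holds C12 to C12' with both methyl groups and three E alkenes. The demand is mono-olefination of a symmetrical dialdehyde.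

11 ⇒ 10 ⇒ 9 ⇒ 7 + 8. After two oxidation-level changes at C11, the C7=C8 double bond is cut; C8 to C11, the C9 methyl and the E C9=C10 alkene come from 8. The ring piece shrinks to a C10 unit with C7 at the formyl level. The forward olefination must occur at a carbonyl flanked by two fully substituted carbons and give E at C7=C8.

7 ⇒ 6 ⇒ 4 (through 5). C7 is taken back to the alcohol level and the two silyl groups are removed. The masking is needed because a free C5 or C6 hydroxyl beside the C7 formyl group would open retro-aldol and α-ketol pathways under basic olefination. The demand is differentiation of one primary from two tertiary hydroxyls.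

4 ⇒ 3. The C5–OH bond is cut and the oxygen on C6 is tied to C5 as an oxirane, so the trans-diol becomes a cis-fused epoxide. A relative-configuration problem becomes a ring opening. The forward step needs attack of water at C5 only, with inversion, and an untouched C6–O bond.

3 ⇒ 2. Both C–O bonds of the oxirane are cut, leaving the tetrasubstituted C5=C6 alkene of an achiral allylic alcohol. Two stereocentres and one ring vanish in a single retrosynthetic step. The forward step must deliver oxygen to one enantiotopic face, with the C7 hydroxyl as the handle.

2 ⇒ 1. The C7 carbinol is taken back to the formyl group of a commercial terpenoid. The only demand is 1,2-reduction.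

## Other disconnections considered

Alternative 1: The cut removes the C14–C15 and C15'–C14' single bonds. The C15=C15' ethene unit would come from the bifunctional reagent (E)-1-tributylstannyl-2-pinacolborylethene A2, and the rest from the iodo-dienoate A1 and the ring-bearing tetraenyl iodide A3. In the forward sense Pd(PPh3)4, a zerovalent palladium catalyst, would first join A1 to the tin terminus of A2 (Stille coupling). Once aqueous base is added it would join the boron terminus to A3 (Suzuki coupling), giving the ethyl ester A4 in one pot; A4 is the same compound as 19.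
- In its favour: both couplings retain alkene geometry, so every E double bond is fixed in a fragment before assembly. The conditions are nearly neutral and should tolerate the free diol, and two bonds are made in one operation.
- Where it is better: control of alkene geometry, because the olefinations of the chosen route create their double bonds and can leak Z isomers.
- Against it here: the cut does not touch the C5/C6 problem, so A3 would still have to be built from a ring piece such as 11. A3 ends in a trisubstituted E vinyl iodide on a tetraene, which costs steps and is light- and acid-sensitive. Tin residues must be removed from a polyene acid, and the order of the two transmetalations must hold to avoid oligomers.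
- Comparison: mechanistically it is a pair of stereoretentive sp2–sp2 couplings against stereogenerating carbonyl olefinations. Structurally it joins the halves at C15 instead of C11=C12. The final assembly is shorter, but making A1 and A3 restores the balance, so the two plans are about equal in length.

Alternative 2: The cut is the C5–C6 ring bond. The keto-aldehyde A5 (2,2-dimethyl-6-oxoheptanal) would be cyclised by a chiral triazolium-derived carbene. The carbene turns the C6 formyl group into an acyl anion equivalent (Breslow intermediate) that adds to the C5 ketone, closing the six-membered ring and setting C5 in the hydroxy ketone A6.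
- In its favour: it is catalytic and metal-free, and it forms the ring and the C5 carbinol without an inversion step.
- Where it is better: the C6 carbonyl of A6 lets C7 be attached by adding an alkynyl or alkenyl nucleophile to a ketone, which avoids the olefination of a doubly neopentyl aldehyde in step 6.
- Against it here: the catalyst sets only C5. C6 would depend on the facial preference of an addition to a hindered α-hydroxy ketone between two fully substituted carbons, where the nucleophile must enter on the side of the C5 hydroxyl. An aldehyde with a quaternary α-carbon is slow to form the Breslow intermediate, the methyl ketone acceptor is enolisable, and benzoin addition to a ketone is reversible. A5 must also be made first.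
- Comparison: the chosen plan takes the ring from a commercial terpenoid and derives both centres from one ligand-controlled step whose relative outcome is fixed by mechanism (syn addition, anti opening). This alternative has to make a skeletal bond and then a second, substrate-controlled stereocentre. Up to the ring building block the step counts are about equal; after it the alternative could be shorter if a longer enyne nucleophile were added at C6.

Alternative 3: The cut is the C1–C6 ring bond. In the acyclic ynone A7 the C5 stereocentre is already present as a triethylsilyl ether. Fe(acac)3 and PhSiH3 in ethanol would generate an iron hydride that passes a hydrogen atom to C2 of the trisubstituted alkene. The tertiary C1 radical would then add to the C6 carbonyl (6-exo) to give, after reduction of the alkoxy radical, the ring-closed carbinol A8.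
- In its favour: it forges the most congested ring bond, between a quaternary carbon and a tertiary carbinol, under mild and nearly neutral conditions.
- Where it is equal or better: C5 can be taken from a chiral-pool tertiary alcohol, so the absolute configuration does not rest on a face rule. C7 and C8 are already on C6 as an alkyne, which again avoids step 6.
- Against it here: radical addition to a carbonyl is reversible through β-scission of the alkoxy radical, simple reduction of the C1 radical competes, and the ynone offers a second acceptor site. The C6 configuration depends on the conformational bias of the C5 silyl ether and is not under reagent control. A7 needs a multistep synthesis, and the alkyne must later become an E alkene.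
- Comparison: mechanistically it is an open-shell chain process with less precedent for this acceptor type, against a concerted two-electron oxygen transfer on a well-precedented substrate class. Structurally it builds the ring that the chosen plan buys. It is longer up to the ring building block, though better placed for chain attachment.

Key step: step 2

## Route

Step 1
Reactants: 1 β-cyclocitral (2,6,6-trimethylcyclohex-1-ene-1-carbaldehyde)
Product: 2 β-cyclogeraniol ((2,6,6-trimethylcyclohex-1-en-1-yl)methanol)
Conditions: NaBH4, MeOH, 0 °C
Reagents that add atoms: none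
Why: Borohydride 1,2-reduction of the enal carbonyl; the tetrasubstituted alkene is untouched and no stereocentre is formed.

Step 2
Reactants: 2 β-cyclogeraniol
Product: 3 [(1S,6S)-2,2,6-trimethyl-7-oxabicyclo[4.1.0]heptan-1-yl]methanol
Conditions: tBuOOH (anhydrous, isooctane), Ti(OiPr)4 (10–20 mol %), L-(+)-diethyl tartrate (12–24 mol %), 4 Å molecular sieves, CH2Cl2, −20 °C; aqueous NaOH/brine work-up at 0 °C
Reagents that add atoms: tert-butyl hydroperoxide, CC(C)(C)OO
Why: Katsuki–Sharpless asymmetric epoxidation, the closest precedent being the same reaction on cyclic tetrasubstituted primary allylic alcohols. The alkoxide of 2 and the tert-butyl peroxide both bind the dimeric complex [Ti(OiPr)2(tartrate)]2 formed from Ti(OiPr)4 and the tartrate ester, and the distal peroxide oxygen is passed to C5=C6 in one concerted step through a spiro transition state. The oxirane is thus closed by suprafacial oxygen-atom transfer (a concerted [2+1] addition with both C–O bonds formed on the same face), not by a tethered cyclisation, so no Baldwin mode applies. C5 and C6 are created together: their cis relationship follows from the concerted syn addition, and their absolute sense from the tartrate, L-(+)-diethyl tartrate being expected to deliver oxygen to the face that gives the 2S-type arrangement at C6, that is (1S,6S)-3. The only selectivity required is between the two enantiotopic faces, because 2 is achiral and has a single alkene; it is secured by the C7 hydroxyl, which anchors the substrate to titanium and places one face under the bound peroxide. The electron-rich tetrasubstituted alkene should react readily despite its hindrance. Because the tetrasubstituted epoxide is sensitive to Lewis acids, the titanium loading is kept catalytic with sieves, the temperature low and the work-up non-acidic.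

Step 3
Reactants: 3 [(1S,6S)-2,2,6-trimethyl-7-oxabicyclo[4.1.0]heptan-1-yl]methanol
Product: 4 (1S,2R)-1-(hydroxymethyl)-2,6,6-trimethylcyclohexane-1,2-diol
Conditions: HClO4 (cat., aq.), THF/H2O, 0 °C → rt
Reagents that add atoms: water, O
Why: Acid-catalysed hydrolytic opening of a 2,3-epoxy alcohol: after protonation, water attacks anti (trans-diaxial, Fürst–Plattner) at C5, the carbon better able to bear positive charge, because C6 is neopentyl and inductively deactivated by its CH2OH group; C5 is inverted and the C6–O bond is kept, so the cis-oxirane becomes the trans-diol.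

Step 4
Reactants: 4 (1S,2R)-1-(hydroxymethyl)-2,6,6-trimethylcyclohexane-1,2-diol
Product: 6 [(1S,2R)-2,6,6-trimethyl-1,2-bis(trimethylsilyloxy)cyclohexyl]methanol, via tris(trimethylsilyl) ether 5 (not isolated)
Conditions: Me3SiOTf, Et3N, CH2Cl2, −78 → 0 °C; aq. NaHCO3 wash, crude taken up in MeOH; pyridinium p-toluenesulfonate (cat.), MeOH, 0 °C
Reagents that add atoms: trimethylsilyl trifluoromethanesulfonate, C[Si](C)(C)OS(=O)(=O)C(F)(F)F
Why: Exhaustive silylation with the silyl triflate covers even the doubly neopentyl tertiary hydroxyls, and acid-catalysed methanolysis then removes only the unhindered primary silyl ether (steric differentiation in silyl ether solvolysis, without alkoxide formation and hence without O-to-O silyl migration); the two tertiary ethers that remain block retro-aldol and α-ketol pathways in the aldehyde to come.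

Step 5
Reactants: 6 [(1S,2R)-2,6,6-trimethyl-1,2-bis(trimethylsilyloxy)cyclohexyl]methanol
Product: 7 (1R,2R)-2,6,6-trimethyl-1,2-bis(trimethylsilyloxy)cyclohexane-1-carbaldehyde
Conditions: nPr4N[RuO4] (5 mol %), N-methylmorpholine N-oxide, 4 Å molecular sieves, CH2Cl2, rt
Reagents that add atoms: none
Why: Ley–Griffith oxidation under neutral conditions takes the primary alcohol to the aldehyde; the α-carbon is quaternary, so neither enolisation nor epimerisation is possible and the silyl ethers are untouched.

Step 6
Reactants: 7 (1R,2R)-2,6,6-trimethyl-1,2-bis(trimethylsilyloxy)cyclohexane-1-carbaldehyde; 8 triethyl 3-methyl-4-phosphonocrotonate (ethyl (E)-4-(diethoxyphosphoryl)-3-methylbut-2-enoate)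
Product: 9 ethyl (2E,4E)-3-methyl-5-[(1R,2R)-2,6,6-trimethyl-1,2-bis(trimethylsilyloxy)cyclohexyl]penta-2,4-dienoate
Conditions: 8, LiN(SiMe3)2, THF/DMPU, −78 °C; then 7, −78 °C → rt
Reagents that add atoms: none
Why: Vinylogous Horner–Wadsworth–Emmons olefination: the stabilised phosphonate anion adds to the non-enolisable aldehyde and eliminates phosphate to give the thermodynamically preferred E C7=C8 bond, while C9=C10 keeps the E geometry of 8; no stereocentre is touched.

Step 7
Reactants: 9 ethyl (2E,4E)-3-methyl-5-[(1R,2R)-2,6,6-trimethyl-1,2-bis(trimethylsilyloxy)cyclohexyl]penta-2,4-dienoate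
Product: 10 (2E,4E)-3-methyl-5-[(1R,2R)-2,6,6-trimethyl-1,2-bis(trimethylsilyloxy)cyclohexyl]penta-2,4-dien-1-ol
Conditions: iBu2AlH, CH2Cl2, −78 °C; aq. potassium sodium tartrate (KNaC4H4O6)
Reagents that add atoms: none
Why: Aluminium hydride 1,2-reduction of the conjugated ester to the allylic alcohol at low temperature; the hindered tertiary silyl ethers and the diene are inert and the work-up is neutral.

Step 8
Reactants: 10 (2E,4E)-3-methyl-5-[(1R,2R)-2,6,6-trimethyl-1,2-bis(trimethylsilyloxy)cyclohexyl]penta-2,4-dien-1-ol
Product: 11 (2E,4E)-3-methyl-5-[(1R,2R)-2,6,6-trimethyl-1,2-bis(trimethylsilyloxy)cyclohexyl]penta-2,4-dienal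
Conditions: MnO2 (activated, excess), CH2Cl2, rt, dark
Reagents that add atoms: none
Why: MnO2 oxidises allylic alcohols selectively to enals without over-oxidation and should leave the E geometry and the silyl ethers unchanged.

Step 9
Reactants: 12 (2E,4E,6E)-2,7-dimethylocta-2,4,6-trienedial; 13 ethyl (triphenylphosphoranylidene)acetate
Product: 14 ethyl (2E,4E,6E,8E)-4,9-dimethyl-10-oxodeca-2,4,6,8-tetraenoate
Conditions: 12 (excess), 13, CH2Cl2, rt, dark
Reagents that add atoms: none
Why: Wittig reaction of a stabilised ylide under base-free conditions gives the E enoate; an excess of the symmetrical dialdehyde holds the reaction at mono-olefination and the surplus 12 is recovered.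

Step 10
Reactants: 14 ethyl (2E,4E,6E,8E)-4,9-dimethyl-10-oxodeca-2,4,6,8-tetraenoate
Product: 15 ethyl (2E,4E,6E,8E)-10-hydroxy-4,9-dimethyldeca-2,4,6,8-tetraenoate
Conditions: NaBH4, EtOH/THF, −20 → 0 °C
Reagents that add atoms: none
Why: Borohydride reduces the formyl group in the 1,2-mode much faster than the conjugated ester, giving the allylic alcohol chemoselectively.

Step 11
Reactants: 15 ethyl (2E,4E,6E,8E)-10-hydroxy-4,9-dimethyldeca-2,4,6,8-tetraenoate
Product: 16 ethyl (2E,4E,6E,8E)-10-bromo-4,9-dimethyldeca-2,4,6,8-tetraenoate
Conditions: PBr3, pyridine (cat.), Et2O, −10 → 0 °C, dark; used crude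
Reagents that add atoms: phosphorus tribromide, BrP(Br)Br
Why: Conversion of an allylic alcohol into the allylic bromide through its phosphite ester; the primary, fully conjugated bromide is the thermodynamic regioisomer, so allylic transposition is not expected to persist.

Step 12
Reactants: 16 ethyl (2E,4E,6E,8E)-10-bromo-4,9-dimethyldeca-2,4,6,8-tetraenoate
Product: 17 ethyl (2E,4E,6E,8E)-10-(diethoxyphosphoryl)-4,9-dimethyldeca-2,4,6,8-tetraenoate
Conditions: P(OEt)3, toluene, 90 °C, dark
Reagents that add atoms: triethyl phosphite, CCOP(OCC)OCC
Why: Michaelis–Arbuzov reaction: SN2 attack of the phosphite on the allylic bromide and dealkylation of the phosphonium salt by bromide give the phosphonate with the E alkenes unchanged.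

Step 13
Reactants: 11 (2E,4E)-3-methyl-5-[(1R,2R)-2,6,6-trimethyl-1,2-bis(trimethylsilyloxy)cyclohexyl]penta-2,4-dienal; 17 ethyl (2E,4E,6E,8E)-10-(diethoxyphosphoryl)-4,9-dimethyldeca-2,4,6,8-tetraenoate
Product: 18 ethyl (2E,4E,6E,8E,10E,12E,14E)-4,9,13-trimethyl-15-[(1R,2R)-2,6,6-trimethyl-1,2-bis(trimethylsilyloxy)cyclohexyl]pentadeca-2,4,6,8,10,12,14-heptaenoate
Conditions: 17, NaN(SiMe3)2, THF, −78 °C; then 11, −78 → 0 °C, dark
Reagents that add atoms: none
Why: Vinylogous Horner–Wadsworth–Emmons olefination between enal 11 and the stabilised anion of 17 forms the C11=C12 bond with E preference through reversible addition; the reversed methyl pattern at C13/C13' arrives intact in 17.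

Step 14
Reactants: 18 ethyl (2E,4E,6E,8E,10E,12E,14E)-4,9,13-trimethyl-15-[(1R,2R)-2,6,6-trimethyl-1,2-bis(trimethylsilyloxy)cyclohexyl]pentadeca-2,4,6,8,10,12,14-heptaenoate
Product: 20 (2E,4E,6E,8E,10E,12E,14E)-15-[(1R,2R)-1,2-dihydroxy-2,6,6-trimethylcyclohexyl]-4,9,13-trimethylpentadeca-2,4,6,8,10,12,14-heptaenoic acid, via diol ethyl ester 19 (not isolated)
Conditions: nBu4NF, THF, 0 °C → rt; then LiOH, MeOH/H2O, rt, dark, argon; cold dilute HCl to pH 5
Reagents that add atoms: lithium hydroxide, [Li+].[OH-]
Why: Fluoride cleaves the two tertiary Si–O bonds (driven by the Si–F bond) and hydroxide then saponifies the ethyl ester by acyl substitution; nothing acidic reaches the tertiary allylic C6 alcohol until a brief, cold, weakly acidic work-up, so C5 and C6 are not disturbed.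

## Compound list

1 | β-cyclocitral (2,6,6-trimethylcyclohex-1-ene-1-carbaldehyde) | CC1=C(C=O)C(C)(C)CCC1 | starting material
2 | β-cyclogeraniol ((2,6,6-trimethylcyclohex-1-en-1-yl)methanol) | CC1=C(CO)C(C)(C)CCC1 | intermediate
3 | [(1S,6S)-2,2,6-trimethyl-7-oxabicyclo[4.1.0]heptan-1-yl]methanol | OC[C@@]12C(C)(C)CCC[C@]1(C)O2 | intermediate
4 | (1S,2R)-1-(hydroxymethyl)-2,6,6-trimethylcyclohexane-1,2-diol | OC[C@@]1(O)C(C)(C)CCC[C@@]1(C)O | intermediate
5 | (1S,2R)-2,6,6-trimethyl-1,2-bis(trimethylsilyloxy)-1-[(trimethylsilyloxy)methyl]cyclohexane | C[Si](C)(C)OC[C@@]1(O[Si](C)(C)C)C(C)(C)CCC[C@@]1(C)O[Si](C)(C)C | intermediate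
6 | [(1S,2R)-2,6,6-trimethyl-1,2-bis(trimethylsilyloxy)cyclohexyl]methanol | OC[C@@]1(O[Si](C)(C)C)C(C)(C)CCC[C@@]1(C)O[Si](C)(C)C | intermediate
7 | (1R,2R)-2,6,6-trimethyl-1,2-bis(trimethylsilyloxy)cyclohexane-1-carbaldehyde | O=C[C@@]1(O[Si](C)(C)C)C(C)(C)CCC[C@@]1(C)O[Si](C)(C)C | intermediate
8 | triethyl 3-methyl-4-phosphonocrotonate (ethyl (E)-4-(diethoxyphosphoryl)-3-methylbut-2-enoate) | CCOC(=O)/C=C(C)/CP(=O)(OCC)OCC | starting material
9 | ethyl (2E,4E)-3-methyl-5-[(1R,2R)-2,6,6-trimethyl-1,2-bis(trimethylsilyloxy)cyclohexyl]penta-2,4-dienoate | CCOC(=O)/C=C(C)/C=C/[C@@]1(O[Si](C)(C)C)C(C)(C)CCC[C@@]1(C)O[Si](C)(C)C | intermediate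
10 | (2E,4E)-3-methyl-5-[(1R,2R)-2,6,6-trimethyl-1,2-bis(trimethylsilyloxy)cyclohexyl]penta-2,4-dien-1-ol | OC/C=C(C)/C=C/[C@@]1(O[Si](C)(C)C)C(C)(C)CCC[C@@]1(C)O[Si](C)(C)C | intermediate
11 | (2E,4E)-3-methyl-5-[(1R,2R)-2,6,6-trimethyl-1,2-bis(trimethylsilyloxy)cyclohexyl]penta-2,4-dienal | O=C/C=C(C)/C=C/[C@@]1(O[Si](C)(C)C)C(C)(C)CCC[C@@]1(C)O[Si](C)(C)C | intermediate
12 | (2E,4E,6E)-2,7-dimethylocta-2,4,6-trienedial | O=C/C(C)=C/C=C/C=C(C)/C=O | starting material
13 | ethyl (triphenylphosphoranylidene)acetate | CCOC(=O)C=P(c1ccccc1)(c1ccccc1)c1ccccc1 | starting material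
14 | ethyl (2E,4E,6E,8E)-4,9-dimethyl-10-oxodeca-2,4,6,8-tetraenoate | CCOC(=O)/C=C/C(C)=C/C=C/C=C(C)/C=O | intermediate
15 | ethyl (2E,4E,6E,8E)-10-hydroxy-4,9-dimethyldeca-2,4,6,8-tetraenoate | CCOC(=O)/C=C/C(C)=C/C=C/C=C(C)/CO | intermediate
16 | ethyl (2E,4E,6E,8E)-10-bromo-4,9-dimethyldeca-2,4,6,8-tetraenoate | CCOC(=O)/C=C/C(C)=C/C=C/C=C(C)/CBr | intermediate
17 | ethyl (2E,4E,6E,8E)-10-(diethoxyphosphoryl)-4,9-dimethyldeca-2,4,6,8-tetraenoate | CCOC(=O)/C=C/C(C)=C/C=C/C=C(C)/CP(=O)(OCC)OCC | intermediate
18 | ethyl (2E,4E,6E,8E,10E,12E,14E)-4,9,13-trimethyl-15-[(1R,2R)-2,6,6-trimethyl-1,2-bis(trimethylsilyloxy)cyclohexyl]pentadeca-2,4,6,8,10,12,14-heptaenoate | CCOC(=O)/C=C/C(C)=C/C=C/C=C(C)/C=C/C=C(C)/C=C/[C@@]1(O[Si](C)(C)C)C(C)(C)CCC[C@@]1(C)O[Si](C)(C)C | intermediate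
19 | ethyl (2E,4E,6E,8E,10E,12E,14E)-15-[(1R,2R)-1,2-dihydroxy-2,6,6-trimethylcyclohexyl]-4,9,13-trimethylpentadeca-2,4,6,8,10,12,14-heptaenoate | CCOC(=O)/C=C/C(C)=C/C=C/C=C(C)/C=C/C=C(C)/C=C/[C@@]1(O)C(C)(C)CCC[C@@]1(C)O | intermediate
20 | (2E,4E,6E,8E,10E,12E,14E)-15-[(1R,2R)-1,2-dihydroxy-2,6,6-trimethylcyclohexyl]-4,9,13-trimethylpentadeca-2,4,6,8,10,12,14-heptaenoic acid ((5R,6R)-5,6-dihydroxy-5,6-dihydro-10'-apo-β-caroten-10'-oic acid) | CC(/C=C/C=C(C)/C=C/[C@@]1(O)C(C)(C)CCC[C@@]1(C)O)=C\C=C\C=C(C)\C=C\C(=O)O | target

## Step count and least certain steps

Total: 14 steps. Longest linear sequence: 10 steps (steps 1–8, 13, 14, from 1); the side branch (steps 9–12) joins at step 13.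

Key step (step 2). What may go wrong is incomplete enantioface discrimination on the hindered tetrasubstituted alkene, together with titanium-promoted opening of the labile oxirane during the reaction or the work-up. The fallback sets out from 3 of insufficient enantiomeric purity and returns to 3. Acylation with 4-nitrobenzoyl chloride and Et3N in CH2Cl2 should give the ester [(1S,6S)-2,2,6-trimethyl-7-oxabicyclo[4.1.0]heptan-1-yl]methyl 4-nitrobenzoate F1, expected to be crystalline. Recrystallisation would enrich the major enantiomer, and mild methanolysis (K2CO3, MeOH, 0 °C) would return upgraded 3. This replaces reliance on catalyst control alone by crystallisation-based enrichment.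

Step 3. What may go wrong is loss of regio- and stereocontrol through a free tertiary cation at C5: capture of water from the front side, proton loss to allylic alcohols, or a 1,2-shift with ring contraction. The fallback sets out from 2 and returns at 4, inverting C6 under base instead of C5 under acid. Epoxidation of 2 as in step 2 but with D-(−)-diethyl tartrate should give the enantiomer [(1R,6R)-2,2,6-trimethyl-7-oxabicyclo[4.1.0]heptan-1-yl]methanol F2. Heating F2 with aqueous NaOH in tBuOH sets up a Payne rearrangement, in which the C7 alkoxide displaces the oxirane oxygen at C6 with inversion to give the spiro-epoxide (3S,4R)-4,8,8-trimethyl-1-oxaspiro[2.5]octan-4-ol F3. Hydroxide then opens F3 at the unhindered C7 methylene. Inversion at C6 of the enantiomeric epoxide leads to the same triol 4, and no cation is involved.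

Step 4. What may go wrong is over-cleavage, or migration of a silyl group from a hindered tertiary oxygen to the freed primary oxygen, leading to loss of the tertiary silyl ethers. The fallback sets out from 4 and returns at 6 by orthogonal protection. Selective acetylation of the primary hydroxyl (Ac2O, pyridine, 0 °C) gives [(1S,2R)-1,2-dihydroxy-2,6,6-trimethylcyclohexyl]methyl acetate F4. Silylation of both tertiary hydroxyls (Me3SiOTf, Et3N, CH2Cl2) gives [(1S,2R)-2,6,6-trimethyl-1,2-bis(trimethylsilyloxy)cyclohexyl]methyl acetate F5. Reductive removal of the acetate with iBu2AlH at −78 °C then gives 6 without any solvolysis.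

Step 6. What may go wrong is slow addition of the stabilised vinylogous anion to the doubly neopentyl aldehyde, E/Z equilibration of the allylic anion (leakage to the 9Z isomer), or a silyl shift onto the intermediate alkoxide that blocks the elimination. The fallback sets out from 7 and returns at 9, dividing the task into two smaller olefinations. Horner–Wadsworth–Emmons reaction of 7 with diethyl (2-oxopropyl)phosphonate and NaH in THF gives the enone (E)-4-[(1R,2R)-2,6,6-trimethyl-1,2-bis(trimethylsilyloxy)cyclohexyl]but-3-en-2-one F6. A second olefination of the methyl ketone with triethyl phosphonoacetate and NaH, followed by chromatographic removal of the 9Z isomer, gives 9.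

Step 13. What may go wrong is low reactivity or ambident reaction of the highly delocalised tetraenyl phosphonate anion, and E/Z scrambling at C13=C14 or at the new C11=C12 bond. The fallback reverses the polarity of the same bond formation; it sets out from 10 (with 14 as partner) and returns at 18. Appel bromination (CBr4, PPh3, 2,6-lutidine, CH2Cl2, −20 °C) gives (1R,2R)-1-[(1E,3E)-5-bromo-3-methylpenta-1,3-dien-1-yl]-2,6,6-trimethyl-1,2-bis(trimethylsilyloxy)cyclohexane F7. Arbuzov reaction with P(OEt)3 gives diethyl {(2E,4E)-3-methyl-5-[(1R,2R)-2,6,6-trimethyl-1,2-bis(trimethylsilyloxy)cyclohexyl]penta-2,4-dien-1-yl}phosphonate F8. Deprotonation with NaN(SiMe3)2 in THF at −78 °C and addition of aldehyde 14 then gives 18.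

## Further compounds

F1 | step 2 | [(1S,6S)-2,2,6-trimethyl-7-oxabicyclo[4.1.0]heptan-1-yl]methyl 4-nitrobenzoate | O=C(OC[C@@]12C(C)(C)CCC[C@]1(C)O2)c1ccc(cc1)[N+](=O)[O-]
F2 | step 3 | [(1R,6R)-2,2,6-trimethyl-7-oxabicyclo[4.1.0]heptan-1-yl]methanol | OC[C@]12C(C)(C)CCC[C@@]1(C)O2
F3 | step 3 | (3S,4R)-4,8,8-trimethyl-1-oxaspiro[2.5]octan-4-ol | C1O[C@@]12C(C)(C)CCC[C@@]2(C)O
F4 | step 4 | [(1S,2R)-1,2-dihydroxy-2,6,6-trimethylcyclohexyl]methyl acetate | CC(=O)OC[C@@]1(O)C(C)(C)CCC[C@@]1(C)O
F5 | step 4 | [(1S,2R)-2,6,6-trimethyl-1,2-bis(trimethylsilyloxy)cyclohexyl]methyl acetate | CC(=O)OC[C@@]1(O[Si](C)(C)C)C(C)(C)CCC[C@@]1(C)O[Si](C)(C)C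
F6 | step 6 | (E)-4-[(1R,2R)-2,6,6-trimethyl-1,2-bis(trimethylsilyloxy)cyclohexyl]but-3-en-2-one | CC(=O)/C=C/[C@@]1(O[Si](C)(C)C)C(C)(C)CCC[C@@]1(C)O[Si](C)(C)C
F7 | step 13 | (1R,2R)-1-[(1E,3E)-5-bromo-3-methylpenta-1,3-dien-1-yl]-2,6,6-trimethyl-1,2-bis(trimethylsilyloxy)cyclohexane | BrC/C=C(C)/C=C/[C@@]1(O[Si](C)(C)C)C(C)(C)CCC[C@@]1(C)O[Si](C)(C)C
F8 | step 13 | diethyl {(2E,4E)-3-methyl-5-[(1R,2R)-2,6,6-trimethyl-1,2-bis(trimethylsilyloxy)cyclohexyl]penta-2,4-dien-1-yl}phosphonate | CCOP(=O)(OCC)C/C=C(C)/C=C/[C@@]1(O[Si](C)(C)C)C(C)(C)CCC[C@@]1(C)O[Si](C)(C)C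
A1 | alternative 1 | ethyl (2E,4E)-5-iodo-4-methylpenta-2,4-dienoate | CCOC(=O)/C=C/C(C)=C/I
A2 | alternative 1 | (E)-tributyl[2-(4,4,5,5-tetramethyl-1,3,2-dioxaborolan-2-yl)ethenyl]stannane | CCCC[Sn](CCCC)(CCCC)/C=C/B1OC(C)(C)C(C)(C)O1
A3 | alternative 1 | (1R,2R)-1-[(1E,3E,5E,7E)-8-iodo-3,7-dimethylocta-1,3,5,7-tetraen-1-yl]-2,6,6-trimethylcyclohexane-1,2-diol | I/C=C(C)/C=C/C=C(C)/C=C/[C@@]1(O)C(C)(C)CCC[C@@]1(C)O
A4 | alternative 1 | ethyl (2E,4E,6E,8E,10E,12E,14E)-15-[(1R,2R)-1,2-dihydroxy-2,6,6-trimethylcyclohexyl]-4,9,13-trimethylpentadeca-2,4,6,8,10,12,14-heptaenoate | CCOC(=O)/C=C/C(C)=C/C=C/C=C(C)/C=C/C=C(C)/C=C/[C@@]1(O)C(C)(C)CCC[C@@]1(C)O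
A5 | alternative 2 | 2,2-dimethyl-6-oxoheptanal | CC(=O)CCCC(C)(C)C=O
A6 | alternative 2 | (R)-2-hydroxy-2,6,6-trimethylcyclohexanone | O=C1C(C)(C)CCC[C@@]1(C)O
A7 | alternative 3 | (R)-4,8-dimethyl-4-(triethylsilyloxy)-1-(trimethylsilyl)non-7-en-1-yn-3-one | C[Si](C)(C)C#CC(=O)[C@@](C)(CCC=C(C)C)O[Si](CC)(CC)CC
A8 | alternative 3 | (1S,2R)-2,6,6-trimethyl-2-(triethylsilyloxy)-1-[(trimethylsilyl)ethynyl]cyclohexan-1-ol | C[Si](C)(C)C#C[C@@]1(O)C(C)(C)CCC[C@@]1(C)O[Si](CC)(CC)CC
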